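The target is cut at the single bond between the alkene CH and the methine attached to C2 of ring A (the pyranone bearing the hydroxypentyl chain). This methine is a vinylogous α-keto position, so its chloride releases a stabilised planar radical. A ligand-controlled nickel reductive coupling of the E-alkenyl bromide of the ring B half (both esters in place) with the epimeric chloride of the ring A half joins the halves and funnels both chloride epimers into the S centre. Both halves grow from one Evans syn-aldol adduct: directly for the ring A side chain, and through its β-keto imide (anti,anti aldol, syn reduction) for the ring B stereotetrad.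

Key step: step 19

Remark on the chemistry: 4-methylheptane-3,5-dione (7) is taken to be purchasable; the ligand enantiomer in step 19 is the one expected, by analogy with secondary benzylic chlorides, to give the S centre, and its antipode would be used if a model coupling showed the opposite sense.

Step 1
Reactants: 1 (R)-4-benzyl-3-propanoyl-1,3-oxazolidin-2-one; 2 propanal
Product: 4 syn-aldol imide (2R,3S), via dibutylboron Z-enolate 3 (not isolated)
Conditions: Bu2BOTf, Et3N, CH2Cl2, 0 °C; then 2, −78 → 0 °C; then pH 7 buffer, MeOH, H2O2, 0 °C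
Reagents that add atoms: none
Why: Evans syn aldol reaction, in which the Z-boron enolate reacts through a closed Zimmerman–Traxler chair and the benzyl group of the R auxiliary shields one enolate face, which should set the 2R,3S syn pair.

Step 2
Reactants: 4 syn-aldol imide
Product: 5 β-hydroxy Weinreb amide
Conditions: MeONHMe·HCl, Me3Al, CH2Cl2, −20 → 0 °C; then aq. potassium sodium tartrate
Reagents that add atoms: N,O-dimethylhydroxylamine hydrochloride, CNOC.Cl
Why: Weinreb transamination of an aldol imide, in which the free β-hydroxyl binds aluminium and steers the amide to the exocyclic carbonyl, so the auxiliary is released without touching either stereocentre.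

Step 3
Reactants: 5 β-hydroxy Weinreb amide
Product: 6 TBS-protected Weinreb amide
Conditions: TBSOTf, 2,6-lutidine, CH2Cl2, −78 → 0 °C
Reagents that add atoms: tert-butyldimethylsilyl triflate, CC(C)(C)[Si](C)(C)OS(=O)(=O)C(F)(F)F
Why: Standard silylation of a secondary alcohol, needed because the later dianion, cyclodehydration and enolate steps do not tolerate a free β-hydroxyl.

Step 4
Reactants: 6 TBS-protected Weinreb amide; 7 4-methylheptane-3,5-dione
Product: 9 silyloxy triketone, via dilithium dienolate 8 (not isolated)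
Conditions: 7 (3 equiv), LiN(iPr)2 (6 equiv), THF, −78 → 0 °C; then 6, −78 → 0 °C; aq. NH4Cl
Reagents that add atoms: none
Why: Claisen-type C-acylation of a β-diketone dianion at its terminal carbon by a Weinreb amide, where the chelated tetrahedral intermediate and the polyanionic product should prevent over-addition and the stereocentres of 6 are not touched (the two new methines between carbonyls are lost in step 5).

Step 5
Reactants: 9 silyloxy triketone
Product: 10 ring A pyranone with ethyl group
Conditions: PPh3, CCl4, THF, rt; aq. NaHCO3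
Reagents that add atoms: none
Why: Cyclodehydration of a 1,3,5-triketone to a 4-pyranone, in which one terminal enol oxygen is activated as an oxyphosphonium group and displaced by the other in an addition–elimination, under conditions mild enough to keep the TBS ether and the side-chain centres.

Step 6
Reactants: 10 ring A pyranone with ethyl group
Product: 12 ring A chloride (both epimers at CHCl), via lithium dienolate 11 (not isolated)
Conditions: LiN(SiMe3)2, THF, −78 °C; then cannulated into C2Cl6, THF, −78 °C
Reagents that add atoms: hexachloroethane, ClC(Cl)(Cl)C(Cl)(Cl)Cl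
Why: Kinetic deprotonation at the less hindered ethyl CH2 gives the exocyclic vinylogous enolate, and its electrophilic chlorination at the exocyclic carbon restores the pyranone; the new C–Cl centre needs no control because step 19 is stereoconvergent.

Step 7
Reactants: 4 syn-aldol imide
Product: 13 β-keto imide
Conditions: SO3·pyridine, DMSO, Et3N, CH2Cl2, −10 °C → rt
Reagents that add atoms: none
Why: Parikh–Doering oxidation; the β-keto imide resists enolisation because of allylic strain, so the methyl-bearing centre should keep its R configuration.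

Step 8
Reactants: 14 methacrolein
Product: 16 (E)-3-bromo-2-methylprop-2-enal, via 2,3-dibromo-2-methylpropanal 15 (not isolated)
Conditions: Br2, CH2Cl2, −78 → 0 °C; then Et3N, 0 °C → rt
Reagents that add atoms: bromine, BrBr
Why: Bromine addition to the alkene followed by base-induced dehydrobromination (loss of the acidic CH2Br proton and the tertiary bromide) should give the conjugated bromo-enal, the E isomer (Br anti to CHO) being the more stable one.

Step 9
Reactants: 13 β-keto imide; 16 (E)-3-bromo-2-methylprop-2-enal
Product: 18 anti,anti-aldol keto imide, via dicyclohexylboron E-enolate 17 (not isolated)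
Conditions: Cy2BCl, EtNMe2, Et2O, 0 °C; then 16, −78 → −20 °C; then pH 7 buffer, MeOH, H2O2, 0 °C
Reagents that add atoms: none
Why: Evans anti,anti aldol of a β-keto imide, in which Cy2BCl/EtNMe2 gives the E-enolate, the chair Zimmerman–Traxler transition state sets the anti C4/C5 pair, and the existing C2 centre directs the aldehyde to the face that places the two methyl groups anti.

Step 10
Reactants: 18 anti,anti-aldol keto imide
Product: 19 TES-protected keto imide
Conditions: Et3SiCl, imidazole, DMF, 0 °C
Reagents that add atoms: chlorotriethylsilane, CC[Si](CC)(CC)Cl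
Why: Silylation of the only hydroxyl under mild base marks this oxygen for the later propionate and leaves the β-keto imide untouched.

Step 11
Reactants: 19 TES-protected keto imide
Product: 20 β-hydroxy imide with complete stereotetrad
Conditions: Zn(BH4)2, Et2O/CH2Cl2, −78 → −20 °C; aq. NH4Cl
Reagents that add atoms: none
Why: Chelation-controlled ketone reduction in which zinc bridges the ketone and imide carbonyls and hydride adds anti to the C2 methyl group (syn C2/C3), a sense reinforced by Felkin control from C4, which should give the 3S alcohol.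

Step 12
Reactants: 20 β-hydroxy imide
Product: 21 β-hydroxy Weinreb amide of the ring B half
Conditions: MeONHMe·HCl, Me3Al, CH2Cl2, −20 → 0 °C; then aq. potassium sodium tartrate
Reagents that add atoms: N,O-dimethylhydroxylamine hydrochloride, CNOC.Cl
Why: Weinreb transamination as in step 2, assisted by the free C3 hydroxyl, with no stereocentre affected.

Step 13
Reactants: 21 β-hydroxy Weinreb amide
Product: 22 bis-silyl Weinreb amide
Conditions: TBSOTf, 2,6-lutidine, CH2Cl2, −78 → 0 °C
Reagents that add atoms: tert-butyldimethylsilyl triflate, CC(C)(C)[Si](C)(C)OS(=O)(=O)C(F)(F)F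
Why: Silylation with the more robust TBS group, orthogonal to the TES ether, so that the two oxygens can later be acylated one after the other.

Step 14
Reactants: 22 bis-silyl Weinreb amide; 7 4-methylheptane-3,5-dione
Product: 24 bis-silyl triketone, via lithium sodium dienolate 23 (not isolated)
Conditions: 7 (3 equiv), NaH (3 equiv), THF, 0 °C; then n-BuLi (2.85 equiv), −78 → 0 °C; then 22, −78 → 0 °C; aq. NH4Cl
Reagents that add atoms: none
Why: Claisen-type acylation of the diketone dianion as in step 4, here generated amine-free (NaH for the central proton, slightly less than one equivalent of n-BuLi for the terminal one) so that neither an amide base nor free alkyllithium meets the alkenyl bromide, which together with the silyl ethers should survive while the four chain stereocentres stay untouched.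

Step 15
Reactants: 24 bis-silyl triketone
Product: 26 ring B pyranone with free allylic alcohol, via bis-silyl pyranone 25 (not isolated)
Conditions: PPh3, CCl4, THF, rt; then MeOH, 0 °C; aq. NaHCO3
Reagents that add atoms: none
Why: Cyclodehydration to the 4-pyranone as in step 5; the HCl set free, once methanol is added, should cleave the allylic TES ether much faster than the hindered secondary TBS ether.

Step 16
Reactants: 26 ring B pyranone with free allylic alcohol
Product: 27 propionate
Conditions: (EtCO)2O, DMAP, Et3N, CH2Cl2, 0 °C → rt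
Reagents that add atoms: propanoic anhydride, CCC(=O)OC(=O)CC
Why: DMAP-catalysed acyl transfer to the only free hydroxyl, with no stereocentre affected.

Step 17
Reactants: 27 propionate
Product: 28 hydroxy propionate
Conditions: HF·pyridine, pyridine, THF, 0 °C → rt
Reagents that add atoms: none
Why: Desilylation with buffered acidic fluoride should spare the propionate and the alkenyl bromide and avoid the 1,3-acyl shift that basic fluoride could trigger.

Step 18
Reactants: 28 hydroxy propionate
Product: 29 alkenyl bromide of the ring B half (acetate and propionate in place)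
Conditions: Ac2O, DMAP, pyridine, CH2Cl2, rt
Reagents that add atoms: acetic anhydride, CC(=O)OC(C)=O
Why: DMAP-catalysed acetylation of the hindered secondary alcohol completes the differentiated diester.

Step 19
Reactants: 29 alkenyl bromide of the ring B half; 12 ring A chloride (both epimers, 1.5 equiv)
Product: 30 TBS ether of the target
Conditions: NiCl2(dme) (10 mol %), cyclopropane-1,1-diyl-bridged bis(indeno-oxazoline) ligand (11 mol %), Mn powder (3 equiv), NaI (0.5 equiv), DMA, 0 °C
Reagents that add atoms: none
Why: Proposed new method: Zerovalent nickel, formed from NiCl2(dme), the ligand and Mn, inserts into the C–Br bond of 29 with retention of the E geometry, while halogen abstraction from either epimer of 12 (through the iodide formed with NaI) gives one planar radical delocalised over C2=C3–C4=O of ring A; capture of this radical at nickel and reductive elimination form the alkenyl–C(sp3) bond. The closest known reaction type is the nickel-catalysed enantioconvergent reductive cross-coupling of alkenyl bromides with racemic secondary benzylic chlorides, and the reasoning is that the pyranonyl-substituted radical should be at least as stabilised and as readily formed as a benzylic one. No ring is closed. The new stereocentre is set by the chiral bis(oxazoline) ligand at the radical-capture and reductive-elimination stage, so the configuration at the C–Cl carbon is irrelevant and both epimers should converge on S; the existing stereocentres are remote from the reacting atoms and are not expected to override the catalyst. The step needs cross-coupling over homocoupling, which the different activation of the C(sp2)–Br bond (two-electron oxidative addition) and of the activated C(sp3)–Cl bond (radical) should provide. It also needs the allylic propionate and the acetate to stay untouched, which the low temperature and the much faster reaction of the alkenyl bromide should secure.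

Step 20
Reactants: 30 TBS ether of the target
Product: 31 target CNP0265513.2
Conditions: HF·pyridine, pyridine, THF, 0 °C → rt
Reagents that add atoms: none
Why: Buffered acidic fluoride cleaves the remaining TBS ether without touching the two esters or the base-sensitive doubly activated methine, which should give the target.

Compound list

1 | (R)-4-benzyl-3-propanoyl-1,3-oxazolidin-2-one | CCC(=O)N1[C@H](Cc2ccccc2)COC1=O | starting material
2 | propanal | CCC=O | starting material
3 | (R)-4-benzyl-3-[(Z)-1-(dibutylboranyloxy)prop-1-en-1-yl]-1,3-oxazolidin-2-one (boron Z-enolate of 1) | C/C=C(\OB(CCCC)CCCC)N1[C@H](Cc2ccccc2)COC1=O | intermediate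
4 | (R)-4-benzyl-3-[(2R,3S)-3-hydroxy-2-methylpentanoyl]-1,3-oxazolidin-2-one | CC[C@H](O)[C@@H](C)C(=O)N1[C@H](Cc2ccccc2)COC1=O | intermediate
5 | (2R,3S)-3-hydroxy-N-methoxy-N,2-dimethylpentanamide | CC[C@H](O)[C@@H](C)C(=O)N(C)OC | intermediate
6 | (2R,3S)-3-[(tert-butyldimethylsilyl)oxy]-N-methoxy-N,2-dimethylpentanamide | CC[C@H](O[Si](C)(C)C(C)(C)C)[C@@H](C)C(=O)N(C)OC | intermediate
7 | 4-methylheptane-3,5-dione | CCC(=O)C(C)C(=O)CC | starting material
8 | dilithium 4-methylhepta-2,4-diene-3,5-diolate (dianion of 7) | [Li+].[Li+].CC=C([O-])C(C)=C([O-])CC | intermediate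
9 | (8R,9S)-9-[(tert-butyldimethylsilyl)oxy]-4,6,8-trimethylundecane-3,5,7-trione (C4 and C6 unassigned, keto–enol mixture) | CC[C@H](O[Si](C)(C)C(C)(C)C)[C@@H](C)C(=O)C(C)C(=O)C(C)C(=O)CC | intermediate
10 | 2-{(2R,3S)-3-[(tert-butyldimethylsilyl)oxy]pentan-2-yl}-6-ethyl-3,5-dimethyl-4H-pyran-4-one | CC[C@H](O[Si](C)(C)C(C)(C)C)[C@@H](C)c1oc(CC)c(C)c(=O)c1C | intermediate
11 | lithium 2-{(2R,3S)-3-[(tert-butyldimethylsilyl)oxy]pentan-2-yl}-6-ethylidene-3,5-dimethyl-6H-pyran-4-olate (vinylogous enolate of 10) | [Li+].CC[C@H](O[Si](C)(C)C(C)(C)C)[C@@H](C)C1=C(C)C([O-])=C(C)C(=CC)O1 | intermediate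
12 | 2-(1-chloroethyl)-6-{(2R,3S)-3-[(tert-butyldimethylsilyl)oxy]pentan-2-yl}-3,5-dimethyl-4H-pyran-4-one (both epimers at the CHCl carbon) | CC[C@H](O[Si](C)(C)C(C)(C)C)[C@@H](C)c1oc(C(C)Cl)c(C)c(=O)c1C | intermediate
13 | (R)-4-benzyl-3-[(R)-2-methyl-3-oxopentanoyl]-1,3-oxazolidin-2-one | CCC(=O)[C@@H](C)C(=O)N1[C@H](Cc2ccccc2)COC1=O | intermediate
14 | methacrolein (2-methylprop-2-enal) | CC(=C)C=O | starting material
15 | 2,3-dibromo-2-methylpropanal (racemic) | CC(Br)(CBr)C=O | intermediate
16 | (E)-3-bromo-2-methylprop-2-enal | O=C/C(C)=C/Br | intermediate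
17 | (R)-4-benzyl-3-[(2R,3E)-3-(dicyclohexylboranyloxy)-2-methylpent-3-enoyl]-1,3-oxazolidin-2-one (boron E-enolate of 13) | C/C=C(/OB(C2CCCCC2)C3CCCCC3)[C@@H](C)C(=O)N1[C@H](Cc4ccccc4)COC1=O | intermediate
18 | (R)-4-benzyl-3-[(2R,4S,5R,6E)-7-bromo-5-hydroxy-2,4,6-trimethyl-3-oxohept-6-enoyl]-1,3-oxazolidin-2-one | O[C@@H](/C(C)=C/Br)[C@H](C)C(=O)[C@@H](C)C(=O)N1[C@H](Cc2ccccc2)COC1=O | intermediate
19 | (R)-4-benzyl-3-{(2R,4S,5R,6E)-7-bromo-2,4,6-trimethyl-3-oxo-5-[(triethylsilyl)oxy]hept-6-enoyl}-1,3-oxazolidin-2-one | CC[Si](CC)(CC)O[C@@H](/C(C)=C/Br)[C@H](C)C(=O)[C@@H](C)C(=O)N1[C@H](Cc2ccccc2)COC1=O | intermediate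
20 | (R)-4-benzyl-3-{(2R,3S,4R,5R,6E)-7-bromo-3-hydroxy-2,4,6-trimethyl-5-[(triethylsilyl)oxy]hept-6-enoyl}-1,3-oxazolidin-2-one | CC[Si](CC)(CC)O[C@@H](/C(C)=C/Br)[C@H](C)[C@H](O)[C@@H](C)C(=O)N1[C@H](Cc2ccccc2)COC1=O | intermediate
21 | (2R,3S,4R,5R,6E)-7-bromo-3-hydroxy-N-methoxy-N,2,4,6-tetramethyl-5-[(triethylsilyl)oxy]hept-6-enamide | CC[Si](CC)(CC)O[C@@H](/C(C)=C/Br)[C@H](C)[C@H](O)[C@@H](C)C(=O)N(C)OC | intermediate
22 | (2R,3S,4R,5R,6E)-7-bromo-3-[(tert-butyldimethylsilyl)oxy]-N-methoxy-N,2,4,6-tetramethyl-5-[(triethylsilyl)oxy]hept-6-enamide | CC[Si](CC)(CC)O[C@@H](/C(C)=C/Br)[C@H](C)[C@H](O[Si](C)(C)C(C)(C)C)[C@@H](C)C(=O)N(C)OC | intermediate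
23 | lithium sodium 4-methylhepta-2,4-diene-3,5-diolate (mixed dianion of 7) | [Li+].[Na+].CC=C([O-])C(C)=C([O-])CC | intermediate
24 | (8R,9S,10R,11R,12E)-13-bromo-9-[(tert-butyldimethylsilyl)oxy]-4,6,8,10,12-pentamethyl-11-[(triethylsilyl)oxy]tridec-12-ene-3,5,7-trione (C4 and C6 unassigned, keto–enol mixture) | CC[Si](CC)(CC)O[C@@H](/C(C)=C/Br)[C@H](C)[C@H](O[Si](C)(C)C(C)(C)C)[C@@H](C)C(=O)C(C)C(=O)C(C)C(=O)CC | intermediate
25 | 2-{(2R,3S,4R,5R,6E)-7-bromo-3-[(tert-butyldimethylsilyl)oxy]-4,6-dimethyl-5-[(triethylsilyl)oxy]hept-6-en-2-yl}-6-ethyl-3,5-dimethyl-4H-pyran-4-one | CC[Si](CC)(CC)O[C@@H](/C(C)=C/Br)[C@H](C)[C@H](O[Si](C)(C)C(C)(C)C)[C@@H](C)c1oc(CC)c(C)c(=O)c1C | intermediate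
26 | 2-{(2R,3S,4S,5R,6E)-7-bromo-3-[(tert-butyldimethylsilyl)oxy]-5-hydroxy-4,6-dimethylhept-6-en-2-yl}-6-ethyl-3,5-dimethyl-4H-pyran-4-one (same spatial arrangement as 25; the C4 label changes by priority only) | O[C@@H](/C(C)=C/Br)[C@H](C)[C@H](O[Si](C)(C)C(C)(C)C)[C@@H](C)c1oc(CC)c(C)c(=O)c1C | intermediate
27 | (1E,3R,4S,5S,6R)-1-bromo-5-[(tert-butyldimethylsilyl)oxy]-6-(6-ethyl-3,5-dimethyl-4-oxo-4H-pyran-2-yl)-2,4-dimethylhept-1-en-3-yl propanoate | CCC(=O)O[C@@H](/C(C)=C/Br)[C@H](C)[C@H](O[Si](C)(C)C(C)(C)C)[C@@H](C)c1oc(CC)c(C)c(=O)c1C | intermediate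
28 | (1E,3R,4R,5S,6R)-1-bromo-6-(6-ethyl-3,5-dimethyl-4-oxo-4H-pyran-2-yl)-5-hydroxy-2,4-dimethylhept-1-en-3-yl propanoate | CCC(=O)O[C@@H](/C(C)=C/Br)[C@H](C)[C@H](O)[C@@H](C)c1oc(CC)c(C)c(=O)c1C | intermediate
29 | (1E,3R,4R,5S,6R)-5-acetoxy-1-bromo-6-(6-ethyl-3,5-dimethyl-4-oxo-4H-pyran-2-yl)-2,4-dimethylhept-1-en-3-yl propanoate | CCC(=O)O[C@@H](/C(C)=C/Br)[C@H](C)[C@H](OC(C)=O)[C@@H](C)c1oc(CC)c(C)c(=O)c1C | intermediate
30 | (2R,3S,4R,5R,6E,8S)-3-acetoxy-8-(6-{(2R,3S)-3-[(tert-butyldimethylsilyl)oxy]pentan-2-yl}-3,5-dimethyl-4-oxo-4H-pyran-2-yl)-2-(6-ethyl-3,5-dimethyl-4-oxo-4H-pyran-2-yl)-4,6-dimethylnon-6-en-5-yl propanoate | CCC(=O)O[C@@H](/C(C)=C/[C@H](C)c1oc([C@H](C)[C@@H](O[Si](C)(C)C(C)(C)C)CC)c(C)c(=O)c1C)[C@H](C)[C@H](OC(C)=O)[C@@H](C)c1oc(CC)c(C)c(=O)c1C | intermediate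
31 | (2R,3S,4R,5R,6E,8S)-3-acetoxy-2-(6-ethyl-3,5-dimethyl-4-oxo-4H-pyran-2-yl)-8-{6-[(2R,3S)-3-hydroxypentan-2-yl]-3,5-dimethyl-4-oxo-4H-pyran-2-yl}-4,6-dimethylnon-6-en-5-yl propanoate (CNP0265513.2) | CCC(=O)O[C@@H](/C(C)=C/[C@H](C)c1oc([C@H](C)[C@@H](O)CC)c(C)c(=O)c1C)[C@H](C)[C@H](OC(C)=O)[C@@H](C)c1oc(CC)c(C)c(=O)c1C | target

Total step count: 20.
Longest linear sequence: 14 steps (1, 7, 9 to 18, 19, 20).

Steps most likely to fail

1. Step 19 (proposed new method). What may go wrong: after halogen abstraction from 12 the radical may be reduced or may dimerise faster than it is captured at nickel; low-valent nickel may ionise the allylic propionate of 29; the ligand may discriminate the two faces of the pyranonyl radical poorly. Fallback with known chemistry, setting out from 12 and 29 and coming back at 30: zinc insertion into 12 (Zn dust, LiCl, THF) should give the secondary organozinc chloride F1, and a Negishi coupling of F1 with 29 (Pd(OAc)2, SPhos, THF, rt) should form the same bond with retention of the E geometry but without control at the new centre. Compound 30 would then be separated by preparative HPLC from its epimer at that centre, the (8R)-diastereomer F2.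

2. Step 14 (the same concern applies to step 4). What may go wrong: attack of the hindered dienolate carbon on the α-branched, β-silyloxy Weinreb amide may be slow, so that proton transfer (loss of configuration next to the amide carbonyl) or simple recovery of 22 takes over. Fallback, setting out from 22 and coming back at 24: reduction of 22 with iBu2AlH (THF, −78 °C) should give the aldehyde F3; aldol addition of the dienolate 23, made as in step 14, to F3 at −78 °C should give the β-hydroxy diketone F4 as a mixture at the new centres; Dess–Martin oxidation of F4 should give 24.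

3. Step 6. What may go wrong: proton transfer from the product to unreacted dienolate 11 may lead to double chlorination or to elimination to the vinylpyranone, and deprotonation may compete at the side-chain methine. Fallback, setting out from 10 and coming back at 12: the dienolate 11 is hydroxylated with 2-(phenylsulfonyl)-3-phenyloxaziridine to the secondary alcohol F5 (the alkoxide formed is not prone to further deprotonation), the alcohol is converted into the mesylate F6 (MsCl, Et3N, CH2Cl2, −20 °C), and displacement with LiCl in DMF should give 12.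

Further compounds
F1 | step 19 | {1-[6-{(2R,3S)-3-[(tert-butyldimethylsilyl)oxy]pentan-2-yl}-3,5-dimethyl-4-oxo-4H-pyran-2-yl]ethyl}zinc chloride (both epimers) | CC[C@H](O[Si](C)(C)C(C)(C)C)[C@@H](C)c1oc(C(C)[Zn]Cl)c(C)c(=O)c1C
F2 | step 19 | (8R)-epimer of 30 | CCC(=O)O[C@@H](/C(C)=C/[C@@H](C)c1oc([C@H](C)[C@@H](O[Si](C)(C)C(C)(C)C)CC)c(C)c(=O)c1C)[C@H](C)[C@H](OC(C)=O)[C@@H](C)c1oc(CC)c(C)c(=O)c1C
F3 | step 14 | (2R,3S,4R,5R,6E)-7-bromo-3-[(tert-butyldimethylsilyl)oxy]-2,4,6-trimethyl-5-[(triethylsilyl)oxy]hept-6-enal | CC[Si](CC)(CC)O[C@@H](/C(C)=C/Br)[C@H](C)[C@H](O[Si](C)(C)C(C)(C)C)[C@@H](C)C=O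
F4 | step 14 | 13-bromo-9-[(tert-butyldimethylsilyl)oxy]-7-hydroxy-4,6,8,10,12-pentamethyl-11-[(triethylsilyl)oxy]tridec-12-ene-3,5-dione (C8 to C11 and the alkene as in 22; mixture at C4, C6 and C7) | CC[Si](CC)(CC)O[C@@H](/C(C)=C/Br)[C@H](C)[C@H](O[Si](C)(C)C(C)(C)C)[C@@H](C)C(O)C(C)C(=O)C(C)C(=O)CC
F5 | step 6 | 2-(1-hydroxyethyl)-6-{(2R,3S)-3-[(tert-butyldimethylsilyl)oxy]pentan-2-yl}-3,5-dimethyl-4H-pyran-4-one (both epimers at the carbinol carbon) | CC[C@H](O[Si](C)(C)C(C)(C)C)[C@@H](C)c1oc(C(C)O)c(C)c(=O)c1C
F6 | step 6 | 1-[6-{(2R,3S)-3-[(tert-butyldimethylsilyl)oxy]pentan-2-yl}-3,5-dimethyl-4-oxo-4H-pyran-2-yl]ethyl methanesulfonate (both epimers) | CC[C@H](O[Si](C)(C)C(C)(C)C)[C@@H](C)c1oc(C(C)OS(C)(=O)=O)c(C)c(=O)c1C
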